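Retrosynthesis: the two ester C–O bonds are cut first, then C10–O (allylic C–H oxidation), C6–H and C5–H (two reductions), then C4–C5 together with the C5–O bond of a temporary epoxide (this closes the cyclopentane), then C1–C2 (conjugate addition) and C8–CH3.
Forward: the seven-membered ring comes from 3-methylcyclohept-2-enone and is turned into the achiral 3,6-dimethylcyclohepta-2,6-dienone; a desymmetrising conjugate addition attaches the C2–C4 chain at C1; the cyclopentane C1–C2–C3–C4–C5 is closed last by an intramolecular Darzens annulation.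
Enabling feature: C5 is the only sp3 α-carbon of the C6 ketone and sits next to quaternary C1, which carries the C2–C3–C4 keto chain. In the target O4 is cis to H5 and anti to both the C1 methyl and O6, which is the pattern left by a tether-enforced cis aldol at C5 followed by inversion at C5 (chloride out, O4 in).
Stereochemistry: C1 from the chiral copper catalyst; C4 and the trans ring fusion from the Darzens geometry plus α-face protonation at C5; C6 from hydroxyl-directed hydride delivery; C10 from hydride attack anti to the C1 methyl group.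
Key step: step 7

Assumption: 3-methylcyclohept-2-en-1-one (1) is taken as a catalogue compound; the other starting materials (6, 19, 23) are commercial.
Numbering: bicyclic compounds are named on the daucane skeleton (C1 ring fusion with CH3, C2, C3, C4 with isopropyl, C5 ring fusion, C6 to C10 round the seven-membered ring, CH3 on C8); β is the face of the C1 methyl group, α the opposite face.

Step 1
Reactants: 1 3-methylcyclohept-2-en-1-one
Product: 3 3-methylcyclohepta-2,6-dien-1-one, via silyl dienol ether 2 (not isolated)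
Conditions: LiN(iPr)2, THF, −78 °C; Me3SiCl; then Pd(OAc)2 (1.05 equiv), MeCN, rt
Reagents that add atoms: none
Why: Kinetic deprotonation at the α′ methylene gives the cross-conjugated silyl dienol ether, and Saegusa–Ito oxidation should return the cross-conjugated dienone; no stereocentre is formed.

Step 2
Reactants: 3 3-methylcyclohepta-2,6-dien-1-one
Product: 5 3,6-dimethylcyclohepta-2,6-dien-1-one, via silyl dienol ether 4 (not isolated)
Conditions: Me2CuLi (from CuI and 2 MeLi), Me3SiCl, THF, −78 °C; then Pd(OAc)2 (1.05 equiv), MeCN, rt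
Reagents that add atoms: lithium dimethylcuprate, [Li+].C[Cu-]C
Why: Cuprate conjugate addition should occur at the unsubstituted β-carbon in preference to the methyl-bearing one, and a second Saegusa–Ito oxidation restores the double bond to give the achiral dienone with two homotopic enone units.

Step 3
Reactants: 5 3,6-dimethylcyclohepta-2,6-dien-1-one; 6 5-bromo-2-methylpent-2-ene
Product: 9 trimethyl{[(3R)-3,6-dimethyl-3-(4-methylpent-3-en-1-yl)cyclohepta-1,6-dien-1-yl]oxy}silane, via Grignard reagent 7 (not isolated), via magnesium dienolate 8 (not isolated)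
Conditions: Mg, Et2O, rt (6 to 7); Cu(OTf)2 (3 mol%), chiral imidazolinium chloride (NHC precursor, 4 mol%), Et2O, −30 °C; then Me3SiCl, Et3N, DMPU, −30 to 0 °C
Reagents that add atoms: chlorotrimethylsilane, C[Si](C)(C)Cl
Why: Copper-catalysed asymmetric conjugate addition of a Grignard reagent to a β-methyl cyclic enone is an established route to all-carbon quaternary centres; here the chiral carbene–copper catalyst (ligand enantiomer chosen for the R centre) selects one of the two enantiotopic enone faces and so sets C1, and silylation fixes the enolate at C5–C6.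

Step 4
Reactants: 9 trimethyl{[(3R)-3,6-dimethyl-3-(4-methylpent-3-en-1-yl)cyclohepta-1,6-dien-1-yl]oxy}silane
Product: 10 (6R)-7-chloro-3,6-dimethyl-6-(4-methylpent-3-en-1-yl)cyclohept-2-en-1-one (both C7 epimers)
Conditions: N-chlorosuccinimide, THF, −20 °C
Reagents that add atoms: N-chlorosuccinimide, O=C1CCC(=O)N1Cl
Why: Electrophilic chlorination of a 2-silyloxy diene takes place at the terminal enol ether carbon (C5 of the target) and gives the α′-chloro enone; the new centre is a mixture, which does not matter because it is enolised in step 7.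

Step 5
Reactants: 10 (6R)-7-chloro-3,6-dimethyl-6-(4-methylpent-3-en-1-yl)cyclohept-2-en-1-one
Product: 11 (6S)-7-chloro-6-[2-(3,3-dimethyloxiran-2-yl)ethyl]-3,6-dimethylcyclohept-2-en-1-one (mixture at C7 and at the oxirane CH)
Conditions: mCPBA, CH2Cl2, 0 °C
Reagents that add atoms: 3-chloroperbenzoic acid, OOC(=O)c1cccc(Cl)c1
Why: Prilezhaev epoxidation should take the electron-rich trisubstituted side-chain alkene and leave the conjugated ring alkene; the oxirane centre is destroyed in step 6.

Step 6
Reactants: 11 (6S)-7-chloro-6-[2-(3,3-dimethyloxiran-2-yl)ethyl]-3,6-dimethylcyclohept-2-en-1-one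
Product: 12 (6S)-7-chloro-3,6-dimethyl-6-(4-methyl-3-oxopentyl)cyclohept-2-en-1-one (both C7 epimers)
Conditions: BF3·OEt2 (0.2 equiv), CH2Cl2, −78 °C
Reagents that add atoms: none
Why: Meinwald rearrangement: Lewis-acid opening at the tertiary oxirane carbon followed by a 1,2-hydride shift should give the isopropyl ketone (C4 of the target).

Step 7
Reactants: 12 (6S)-7-chloro-3,6-dimethyl-6-(4-methyl-3-oxopentyl)cyclohept-2-en-1-one
Product: 14 4α,5α-epoxydauc-7-en-6-one, via lithium chloro-aldolate 13 (not isolated)
Conditions: LiN(SiMe3)2 (1.1 equiv), THF, −78 °C to rt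
Reagents that add atoms: none
Why: Proposed new method: the base removes the only α-hydrogen of the ring ketone (C5–H, acidified by chlorine; C7 is sp2, so no regioisomeric ring enolate and no Favorskii path exist), the α-chloro dienolate adds to the C4 side-chain ketone in a 5-(enolexo)-exo-trig aldol that closes the cyclopentane, and the alkoxide then displaces chloride at C5 in a 3-exo-tet closure to the epoxide. The closest known reaction types are the Darzens condensation of α-chloro ketones with ketones and the closure of halohydrins at ring-fusion carbons; the intramolecular, ring-fusing version with a ketone acceptor is the new element. Because the chain hangs from C1, C4 can bond to C5 only on the face syn to C2, which places chlorine syn to the C1 methyl group, and only the aldolate with O4 anti to chlorine (the chelated one, with isopropyl on the convex face) can close, the other reverting by retro-aldol. Inversion at C5 therefore puts the epoxide oxygen on C4 and C5 anti to the C1 methyl group and swings C6 to the methyl face, which sets the C4 configuration of the target and turns the kinetically enforced cis ring fusion into the trans one. The step needs enolisation at C5 rather than at the side-chain ketone; this rests on the higher acidity of the α-chloro position, proton exchange between the enolates and the irreversible epoxide closure.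

Step 8
Reactants: 14 4α,5α-epoxydauc-7-en-6-one
Product: 16 4α,5α-epoxydauc-8-en-6-one, via potassium dienolate 15 (not isolated)
Conditions: KOt-Bu (1.5 equiv), THF, −20 °C; then AcOH, −78 °C
Reagents that add atoms: none
Why: Deconjugation of an enone: the α′ position is blocked (epoxide carbon), so γ-deprotonation at C9 gives the extended endocyclic dienolate, and kinetic protonation at the α-carbon C7 should give the β,γ-unsaturated ketone; no stereocentre is touched.

Step 9
Reactants: 16 4α,5α-epoxydauc-8-en-6-one
Product: 17 4α-hydroxy-5αH-dauc-8-en-6-one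
Conditions: SmI2 (2.2 equiv), THF–MeOH, −90 °C
Reagents that add atoms: none
Why: Samarium diiodide reduction of an α,β-epoxy ketone cleaves the Cα–O bond and keeps the C4 carbinol; the trivalent samarium chelate between the C4 alkoxide and the enolate oxygen holds the isopropyl group over the β face next to the C1 methyl, so kinetic protonation at C5 should come from the α face and give the trans ring fusion.

Step 10
Reactants: 17 4α-hydroxy-5αH-dauc-8-en-6-one
Product: 18 5αH-dauc-8-ene-4α,6β-diol
Conditions: Me4NBH(OAc)3, MeCN–AcOH, −30 °C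
Reagents that add atoms: none
Why: Evans–Saksena reduction: the borohydride exchanges onto the C4 hydroxyl and delivers hydride intramolecularly to the α face of the C6 ketone, which should give the 1,3-anti diol (6β-OH), and the mildly acidic medium avoids retro-aldol cleavage and C5 epimerisation.

Step 11
Reactants: 18 5αH-dauc-8-ene-4α,6β-diol; 19 4-(chlorocarbonyl)phenyl acetate
Product: 20 6β-(4-acetoxybenzoyloxy)-5αH-dauc-8-en-4α-ol
Conditions: pyridine, DMAP (cat.), CH2Cl2, 0 °C
Reagents that add atoms: none
Why: Acylation with an acid chloride should take the secondary C6 hydroxyl and leave the tertiary C4 hydroxyl.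

Step 12
Reactants: 20 6β-(4-acetoxybenzoyloxy)-5αH-dauc-8-en-4α-ol
Product: 21 6β-(4-acetoxybenzoyloxy)-4α-hydroxy-5αH-dauc-8-en-10-one
Conditions: CrO3, 3,5-dimethylpyrazole, CH2Cl2, −20 °C
Reagents that add atoms: chromium trioxide, O=[Cr](=O)=O
Why: Allylic oxidation of a trisubstituted ring alkene with the CrO3–3,5-dimethylpyrazole complex goes to the methylene next to the vinylic CH (as in the oxidation of Δ5-steroids to 7-ketones), here C10, while C7 is deactivated by the neighbouring acyloxy group; the β-methyl enone results.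

Step 13
Reactants: 21 6β-(4-acetoxybenzoyloxy)-4α-hydroxy-5αH-dauc-8-en-10-one
Product: 22 6β-(4-acetoxybenzoyloxy)-5αH-dauc-8-ene-4α,10β-diol
Conditions: NaBH4, CeCl3·7H2O, MeOH, −78 °C
Reagents that add atoms: none
Why: Luche reduction: 1,2-hydride addition to the enone from the α face, anti to the methyl group on the adjacent quaternary C1, should give the 10β-alcohol.

Step 14
Reactants: 22 6β-(4-acetoxybenzoyloxy)-5αH-dauc-8-ene-4α,10β-diol; 23 3-methylbutanoic anhydride
Product: 24 6β-(4-acetoxybenzoyloxy)-10β-(3-methylbutanoyloxy)-5αH-dauc-8-en-4α-ol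
Conditions: DMAP, Et3N, CH2Cl2, rt
Reagents that add atoms: none
Why: DMAP-catalysed acylation should esterify the secondary allylic C10 hydroxyl; the tertiary C4 hydroxyl does not react.

Step 15
Reactants: 24 6β-(4-acetoxybenzoyloxy)-10β-(3-methylbutanoyloxy)-5αH-dauc-8-en-4α-ol
Product: 25 (3S,3aS,4R,8S,8aS)-3-hydroxy-6,8a-dimethyl-8-[(3-methylbutanoyl)oxy]-3-(propan-2-yl)-1,2,3,3a,4,5,8,8a-octahydroazulen-4-yl 4-hydroxybenzoate
Conditions: pyrrolidine, CH2Cl2, 0 °C
Reagents that add atoms: none
Why: Aminolysis of the aryl acetate: phenyl esters react with amines far faster than the alkyl isovalerate and benzoate esters, so only the phenol should be released.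

Compound list
1 | 3-methylcyclohept-2-en-1-one | CC1=CC(=O)CCCC1 | starting material
2 | trimethyl[(6-methylcyclohepta-1,6-dien-1-yl)oxy]silane | CC1=CC(O[Si](C)(C)C)=CCCC1 | intermediate (not isolated)
3 | 3-methylcyclohepta-2,6-dien-1-one | CC1=CC(=O)C=CCC1 | intermediate
4 | trimethyl[(3,6-dimethylcyclohepta-1,6-dien-1-yl)oxy]silane, racemic | CC1=CC(O[Si](C)(C)C)=CC(C)CC1 | intermediate (not isolated)
5 | 3,6-dimethylcyclohepta-2,6-dien-1-one | CC1=CC(=O)C=C(C)CC1 | intermediate
6 | 5-bromo-2-methylpent-2-ene | CC(C)=CCCBr | starting material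
7 | (4-methylpent-3-en-1-yl)magnesium bromide | CC(C)=CCC[Mg]Br | intermediate (not isolated)
8 | bromomagnesium (3R)-3,6-dimethyl-3-(4-methylpent-3-en-1-yl)cyclohepta-1,6-dien-1-olate | CC1=CC(O[Mg]Br)=C[C@](C)(CCC=C(C)C)CC1 | intermediate (not isolated)
9 | trimethyl{[(3R)-3,6-dimethyl-3-(4-methylpent-3-en-1-yl)cyclohepta-1,6-dien-1-yl]oxy}silane | CC1=CC(O[Si](C)(C)C)=C[C@](C)(CCC=C(C)C)CC1 | intermediate
10 | (6R)-7-chloro-3,6-dimethyl-6-(4-methylpent-3-en-1-yl)cyclohept-2-en-1-one, both C7 epimers | CC1=CC(=O)C(Cl)[C@](C)(CCC=C(C)C)CC1 | intermediate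
11 | (6S)-7-chloro-6-[2-(3,3-dimethyloxiran-2-yl)ethyl]-3,6-dimethylcyclohept-2-en-1-one, mixture at C7 and oxirane CH | CC1=CC(=O)C(Cl)[C@](C)(CCC2OC2(C)C)CC1 | intermediate
12 | (6S)-7-chloro-3,6-dimethyl-6-(4-methyl-3-oxopentyl)cyclohept-2-en-1-one, both C7 epimers | CC1=CC(=O)C(Cl)[C@](C)(CCC(=O)C(C)C)CC1 | intermediate
13 | lithium 5β-chloro-6-oxodauc-7-en-4α-olate (cis-fused: C1–C10 and C5–C6 bonds both α; isopropyl β) | [Li+].CC1=CC(=O)[C@]2(Cl)[C@@]([O-])(C(C)C)CC[C@]2(C)CC1 | intermediate (not isolated)
14 | 4α,5α-epoxydauc-7-en-6-one (C1 methyl β, isopropyl β, C5–C6 bond β) | CC1=CC(=O)[C@]23O[C@]3(C(C)C)CC[C@]2(C)CC1 | intermediate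
15 | potassium 4α,5α-epoxydauca-6,8-dien-6-olate | [K+].CC1=CC[C@@]2(C)CC[C@@]3(C(C)C)O[C@@]23C([O-])=C1 | intermediate (not isolated)
16 | 4α,5α-epoxydauc-8-en-6-one | CC1=CC[C@@]2(C)CC[C@@]3(C(C)C)O[C@@]23C(=O)C1 | intermediate
17 | 4α-hydroxy-5αH-dauc-8-en-6-one (trans-fused) | CC1=CC[C@@]2(C)CC[C@](O)(C(C)C)[C@@H]2C(=O)C1 | intermediate
18 | 5αH-dauc-8-ene-4α,6β-diol | CC1=CC[C@@]2(C)CC[C@](O)(C(C)C)[C@@H]2[C@H](O)C1 | intermediate
19 | 4-(chlorocarbonyl)phenyl acetate (4-acetoxybenzoyl chloride) | CC(=O)Oc1ccc(cc1)C(Cl)=O | starting material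
20 | 6β-(4-acetoxybenzoyloxy)-5αH-dauc-8-en-4α-ol | CC1=CC[C@@]2(C)CC[C@](O)(C(C)C)[C@@H]2[C@H](OC(=O)c2ccc(OC(C)=O)cc2)C1 | intermediate
21 | 6β-(4-acetoxybenzoyloxy)-4α-hydroxy-5αH-dauc-8-en-10-one | CC1=CC(=O)[C@@]2(C)CC[C@](O)(C(C)C)[C@@H]2[C@H](OC(=O)c2ccc(OC(C)=O)cc2)C1 | intermediate
22 | 6β-(4-acetoxybenzoyloxy)-5αH-dauc-8-ene-4α,10β-diol | CC1=C[C@H](O)[C@@]2(C)CC[C@](O)(C(C)C)[C@@H]2[C@H](OC(=O)c2ccc(OC(C)=O)cc2)C1 | intermediate
23 | 3-methylbutanoic anhydride | CC(C)CC(=O)OC(=O)CC(C)C | starting material
24 | 6β-(4-acetoxybenzoyloxy)-10β-(3-methylbutanoyloxy)-5αH-dauc-8-en-4α-ol | CC1=C[C@H](OC(=O)CC(C)C)[C@@]2(C)CC[C@](O)(C(C)C)[C@@H]2[C@H](OC(=O)c2ccc(OC(C)=O)cc2)C1 | intermediate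
25 | (3S,3aS,4R,8S,8aS)-3-hydroxy-6,8a-dimethyl-8-[(3-methylbutanoyl)oxy]-3-(propan-2-yl)-1,2,3,3a,4,5,8,8a-octahydroazulen-4-yl 4-hydroxybenzoate | CC1=C[C@H](OC(=O)CC(C)C)[C@@]2(C)CC[C@](O)(C(C)C)[C@@H]2[C@H](OC(=O)c2ccc(O)cc2)C1 | target

Total step count: 15. Longest linear sequence: 15 steps (1 to 25).

Steps most likely to fail

Step 7 (Darzens annulation, proposed new method). The enolate may equilibrate to the side-chain ketone enolates, which can add to the ring enone, or the lithium aldolate may revert faster than it closes. The fallback sets out from 12 and returns at 14 in two known operations. Soft enolisation of the α-chloro ketone with Sn(OTf)2 and N-ethylpiperidine in CH2Cl2 at −78 °C gives a tin enolate whose chelated aldol closure stops at the isolable cis-fused chlorohydrin, 5β-chloro-4α-hydroxydauc-7-en-6-one F1. This is then closed to 14 with K2CO3 in MeOH at 0 °C.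

Step 8 (deconjugation). γ-Deprotonation at the C8 methyl group, or re-conjugation during the quench, may give double-bond isomer mixtures. The fallback sets out from 14 and returns at 16. The extended enol is fixed covalently with t-BuMe2SiOTf and Et3N as the endocyclic silyl dienol ether, 6-(tert-butyldimethylsilyloxy)-4α,5α-epoxydauca-6,8-diene F2, which can be purified. It is then protonated at C7 under kinetic control with Bu4NF–AcOH at −78 °C.

Step 12 (allylic oxidation). Hydrogen abstraction at the hindered C10 methylene next to quaternary C1 may be slow, so that attack at C7 or the C8 methyl group and over-oxidation compete. The fallback sets out from 20 and returns at 21 by oxygen transfer to the alkene instead of C–H abstraction. A singlet-oxygen ene reaction (O2, tetraphenylporphyrin, light, CH2Cl2) places the hydroperoxide on C8 with shift of the alkene to C9=C10 and gives 6β-(4-acetoxybenzoyloxy)-8-hydroperoxy-5αH-dauc-9-en-4α-ol F3. PPh3 reduces this to the tertiary allylic alcohol 6β-(4-acetoxybenzoyloxy)-5αH-dauc-9-ene-4α,8-diol F4. Pyridinium chlorochromate (C5H5NH[CrO3Cl]) then effects the oxidative 1,3-transposition (Babler–Dauben) to enone 21.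

Further compounds
F1 | step 7 | 5β-chloro-4α-hydroxydauc-7-en-6-one (cis-fused chlorohydrin) | CC1=CC(=O)[C@]2(Cl)[C@@](O)(C(C)C)CC[C@]2(C)CC1
F2 | step 8 | 6-(tert-butyldimethylsilyloxy)-4α,5α-epoxydauca-6,8-diene | CC1=CC[C@@]2(C)CC[C@@]3(C(C)C)O[C@@]23C(O[Si](C)(C)C(C)(C)C)=C1
F3 | step 12 | 6β-(4-acetoxybenzoyloxy)-8-hydroperoxy-5αH-dauc-9-en-4α-ol (C8 configuration not defined) | CC1(OO)C=C[C@@]2(C)CC[C@](O)(C(C)C)[C@@H]2[C@H](OC(=O)c2ccc(OC(C)=O)cc2)C1
F4 | step 12 | 6β-(4-acetoxybenzoyloxy)-5αH-dauc-9-ene-4α,8-diol (C8 configuration not defined) | CC1(O)C=C[C@@]2(C)CC[C@](O)(C(C)C)[C@@H]2[C@H](OC(=O)c2ccc(OC(C)=O)cc2)C1
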